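**Retrosynthetic overview**
- Both quinones are unmasked last from fully substituted, fully oxygenated arenes (fluoride desilylation, then air); the two arenes differ only in O-methyl (ring 1, kept) versus O-benzyl (ring 2, hydrogenolysed).
- Ring 1 is cut at two bonds, C(OMe)–C(=O) and C(OH)–C(chain), giving a four-carbon cyclobutenone from dimethyl squarate and the two carbons of a silyl ynol ether at the chain terminus, joined by a Danheiser benzannulation.
- Enabling feature: in ring 1 the chain-bearing carbon lies between the C–OH carbon and a quinone C=O carbon (a 2-alkyl-1,3-dioxygenated triad, the signature of ynol ether plus ketene carbonyl), and the remaining run C(OH)–C(=O)–C(Me)–C(OMe) is the O,O,C,O pattern of a 4-silyloxy-3-methyl-2-methoxycyclobutenone.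
- Ring 2 is built the same way from the benzyloxy cyclobutenone at the other terminus of a C17 bis(ynol ether), itself made by twofold Kowalski homologation of dimethyl pentadecanedioate.
- Order of ring formation: ring 2 arene (step 9), ring 1 arene (step 10), both quinones (step 12).

Key step: step 10

Assumption: the target has no stereocentre, so all cyclobutenone intermediates are used as racemates; their single stereocentre is erased on aromatisation. Abbreviations: TBS = tert-butyldimethylsilyl, TIPS = triisopropylsilyl, Bn = benzyl. In the SMILES, long methylene chains are written in blocks joined by the explicit single-bond sign (-), which leaves the structure unchanged.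

**Cyclobutenone for ring 1**

Step 1
Reactants: 1 dimethyl squarate
Product: 2 4-hydroxy-2,3-dimethoxycyclobut-2-en-1-one (racemic)
Conditions: LiAlH(O-t-Bu)3 (1.05 equiv), THF, −78 °C; then H2O, 0 °C
Reagents that add atoms: none
Why: 1,2-hydride reduction of one of the two equivalent squarate carbonyls; the product is a less electrophilic vinylogous ester and should not be reduced further at −78 °C, and the new stereocentre forms as a racemate that is erased later.

Step 2
Reactants: 2 4-hydroxy-2,3-dimethoxycyclobut-2-en-1-one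
Product: 3 4-[(TBS)oxy]-2,3-dimethoxycyclobut-2-en-1-one (racemic)
Conditions: TBSCl, imidazole, DMF, 0 °C → rt
Reagents that add atoms: tert-butyldimethylsilyl chloride, CC(C)(C)[Si](C)(C)Cl
Why: standard silylation of a secondary alcohol under mildly basic conditions, which avoid the acid-triggered collapse of 2 to the semisquarate.

Step 3
Reactants: 3 4-[(TBS)oxy]-2,3-dimethoxycyclobut-2-en-1-one
Product: 5 4-[(TBS)oxy]-2-methoxy-3-methylcyclobut-2-en-1-one (racemic), via lithium alkoxide 4 (not isolated)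
Conditions: MeLi, THF, −78 °C; (CF3CO)2O, −78 °C; aq. NaHCO3, 0 °C
Reagents that add atoms: methyllithium, [Li]C; water, O
Why: 1,2-addition of MeLi to the vinylogous ester carbonyl followed by a Stork–Danheiser-type 1,3-carbonyl transposition (ionisation of the tertiary allylic trifluoroacetate to a methoxy-stabilised oxocarbenium ion that is hydrolysed at the former β-carbon) places methyl β and methoxy α to the new carbonyl; because the silyloxy-bearing carbon is bonded to both the carbonyl and the β-carbon, a competing addition–elimination at the β-carbon would give the same constitution.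

**Cyclobutenone for ring 2**

Step 4
Reactants: 6 squaric acid
Product: 7 dibenzyl squarate
Conditions: BnOH (excess), toluene, reflux, Dean–Stark trap
Reagents that add atoms: benzyl alcohol, OCc1ccccc1
Why: azeotropic esterification of the strongly acidic vinylogous diacid, the same way the simple dialkyl squarates are made.

Step 5
Reactants: 7 dibenzyl squarate
Product: 8 2,3-bis(benzyloxy)-4-hydroxycyclobut-2-en-1-one (racemic)
Conditions: LiAlH(O-t-Bu)3 (1.05 equiv), THF, −78 °C; then H2O, 0 °C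
Reagents that add atoms: none
Why: same selective mono-reduction of a squarate carbonyl as in step 1.

Step 6
Reactants: 8 2,3-bis(benzyloxy)-4-hydroxycyclobut-2-en-1-one
Product: 9 2,3-bis(benzyloxy)-4-[(TBS)oxy]cyclobut-2-en-1-one (racemic)
Conditions: TBSCl, imidazole, DMF, 0 °C → rt
Reagents that add atoms: tert-butyldimethylsilyl chloride, CC(C)(C)[Si](C)(C)Cl
Why: same silylation as in step 2.

Step 7
Reactants: 9 2,3-bis(benzyloxy)-4-[(TBS)oxy]cyclobut-2-en-1-one
Product: 11 2-(benzyloxy)-4-[(TBS)oxy]-3-methylcyclobut-2-en-1-one (racemic), via lithium alkoxide 10 (not isolated)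
Conditions: MeLi, THF, −78 °C; (CF3CO)2O, −78 °C; aq. NaHCO3, 0 °C
Reagents that add atoms: methyllithium, [Li]C; water, O
Why: same addition and Stork–Danheiser-type 1,3-carbonyl transposition as in step 3; the β-benzyloxy group is lost and the α-benzyloxy group is kept as the later ring-2 oxygen.

**Chain**

Step 8
Reactants: 12 dimethyl pentadecanedioate
Product: 15 1,17-bis[(TIPS)oxy]heptadeca-1,16-diyne, via bis(dibromoenolate) 13 (not isolated), via bis(ynolate) 14 (not isolated)
Conditions: CH2Br2, lithium 2,2,6,6-tetramethylpiperidide (LiTMP), THF, −78 °C; n-BuLi, −78 °C → rt; i-Pr3SiCl, 0 °C → rt (amounts doubled for the two termini)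
Reagents that add atoms: dibromomethane, BrCBr; triisopropylsilyl chloride, CC(C)[Si](Cl)(C(C)C)C(C)C
Why: twofold Kowalski ester homologation, in which LiCHBr2 adds to each ester, the dibromo ketone enolate undergoes bromine–lithium exchange and a carbenoid 1,2-shift to the ynolate, and O-silylation with the bulky TIPS group should give an isolable bis(ynol ether).

**Annulations and endgame**

Step 9
Reactants: 15 1,17-bis[(TIPS)oxy]heptadeca-1,16-diyne; 11 2-(benzyloxy)-4-[(TBS)oxy]-3-methylcyclobut-2-en-1-one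
Product: 20 4-(benzyloxy)-6-[(TBS)oxy]-5-methyl-3-[(TIPS)oxy]-2-{15-[(TIPS)oxy]pentadec-14-yn-1-yl}phenol, via vinylketene 16 (not isolated), via 4-vinylcyclobutenone 17 (not isolated), via dienylketene 18 (not isolated), via cyclohexadienone 19 (not isolated)
Conditions: toluene, 80 °C → 110 °C, cyclobutenone added slowly to the diyne held in threefold excess; chromatography on Et3N-deactivated silica, surplus diyne recovered unchanged
Reagents that add atoms: none
Why: Danheiser benzannulation (4π ring opening with the silyloxy group outward, regioselective [2+2] cycloaddition with the oxygen-polarised ynol ether, 4π opening, 6π closure, enolisation), an addition in which every atom of both partners ends up in the phenol; with the symmetrical bis(ynol ether) in excess, statistics favour reaction at one terminus only.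

Step 10
Reactants: 20 4-(benzyloxy)-6-[(TBS)oxy]-5-methyl-3-[(TIPS)oxy]-2-{15-[(TIPS)oxy]pentadec-14-yn-1-yl}phenol; 5 4-[(TBS)oxy]-2-methoxy-3-methylcyclobut-2-en-1-one
Product: 25 2-{13-[5-(benzyloxy)-3-[(TBS)oxy]-2-hydroxy-4-methyl-6-[(TIPS)oxy]phenyl]tridecyl}-6-[(TBS)oxy]-4-methoxy-5-methyl-3-[(TIPS)oxy]phenol, via vinylketene 21 (not isolated), via 4-vinylcyclobutenone 22 (not isolated), via dienylketene 23 (not isolated), via cyclohexadienone 24 (not isolated)
Conditions: toluene, 80 °C → 110 °C, cyclobutenone in 1.5-fold excess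
Reagents that add atoms: none
Why: Heating should open 5 by 4π-electrocyclic ring opening (silyloxy group outward) to vinylketene 21, whose ketene C=C adds the ynol ether of 20 in a [2+2] cycloaddition that makes both new bonds at once (ketene carbonyl carbon to the chain-bearing alkyne carbon, methoxy-bearing ketene carbon to the silyloxy-bearing alkyne carbon) to give 22, and 4π opening of 22 (methoxy outward, alkenyl inward) gives the (3Z)-dienylketene 23, which cyclises to dienone 24 and enolises to the phenol. The closest known reaction type is the Danheiser benzannulation of cyclobutenones with trialkylsilyloxyalkynes, which gives 2-alkylresorcinol mono-silyl ethers. The transient four-membered ring closes by the [2+2] cycloaddition and the six-membered ring by thermal disrotatory 6π-electrocyclisation of the dienylketene, which joins the ketene carbon to the silyloxy-bearing alkene terminus. No stereocentre is created for the product, since the sp3 centres of 22 and 24 are transient and the silyloxy-bearing centre of 5 becomes aromatic. The step needs the [2+2] regiochemistry, which the oxygen-polarised triple bond secures (its nucleophilic β-carbon attacks the ketene carbonyl carbon), so that the chain ends up between the phenol OH and the OTIPS group. Chemoselectivity over the free phenol of 20 rests on its 2,6-disubstitution, and the donor-outward torquoselectivity of both ring openings secures the cis-dienylketene geometry required for closure.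

Step 11
Reactants: 25 bis-arene carrying one benzyl ether
Product: 26 2-{13-[3-[(TBS)oxy]-2,5-dihydroxy-4-methyl-6-[(TIPS)oxy]phenyl]tridecyl}-6-[(TBS)oxy]-4-methoxy-5-methyl-3-[(TIPS)oxy]phenol
Conditions: H2 (1 atm), palladium on carbon (Pd/C), EtOAc, rt; filtered under argon and used crude
Reagents that add atoms: none
Why: hydrogenolysis of the aryl benzyl ether; aryl silyl ethers, the methyl ether and the saturated chain are inert, which is what distinguishes ring 2 from ring 1.

Step 12
Reactants: 26 debenzylated bis-arene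
Product: 28 target bis-quinone (CNP0107579.0), via polyphenol 27 (not isolated)
Conditions: n-Bu4NF, AcOH, THF, 0 °C → rt; then O2 (air), rt
Reagents that add atoms: none
Why: fluoride cleaves the four aryl silyl ethers, and the liberated 1,2,4-trihydroxy- and 1,2,4,5-tetrahydroxyarenes should autoxidise in air to the hydroxy-p-quinones, whose stable vinylogous-acid tautomers are those of the target.

**Compound list**

1 | dimethyl squarate (3,4-dimethoxycyclobut-3-ene-1,2-dione) | COC1=C(OC)C(=O)C1=O | starting material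
2 | 4-hydroxy-2,3-dimethoxycyclobut-2-en-1-one (racemic) | COC1=C(OC)C(O)C1=O | intermediate
3 | 4-[(TBS)oxy]-2,3-dimethoxycyclobut-2-en-1-one (racemic) | COC1=C(OC)C(O[Si](C)(C)C(C)(C)C)C1=O | intermediate
4 | lithium 4-[(TBS)oxy]-2,3-dimethoxy-1-methylcyclobut-2-en-1-olate (diastereomer mixture) | [Li+].COC1=C(OC)C(O[Si](C)(C)C(C)(C)C)C1(C)[O-] | intermediate
5 | 4-[(TBS)oxy]-2-methoxy-3-methylcyclobut-2-en-1-one (racemic) | COC1=C(C)C(O[Si](C)(C)C(C)(C)C)C1=O | intermediate
6 | squaric acid (3,4-dihydroxycyclobut-3-ene-1,2-dione) | OC1=C(O)C(=O)C1=O | starting material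
7 | dibenzyl squarate (3,4-bis(benzyloxy)cyclobut-3-ene-1,2-dione) | O=C1C(=O)C(OCc2ccccc2)=C1OCc3ccccc3 | intermediate
8 | 2,3-bis(benzyloxy)-4-hydroxycyclobut-2-en-1-one (racemic) | O=C1C(OCc2ccccc2)=C(OCc3ccccc3)C1O | intermediate
9 | 2,3-bis(benzyloxy)-4-[(TBS)oxy]cyclobut-2-en-1-one (racemic) | O=C1C(OCc2ccccc2)=C(OCc3ccccc3)C1O[Si](C)(C)C(C)(C)C | intermediate
10 | lithium 2,3-bis(benzyloxy)-4-[(TBS)oxy]-1-methylcyclobut-2-en-1-olate (diastereomer mixture) | [Li+].CC1([O-])C(OCc2ccccc2)=C(OCc3ccccc3)C1O[Si](C)(C)C(C)(C)C | intermediate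
11 | 2-(benzyloxy)-4-[(TBS)oxy]-3-methylcyclobut-2-en-1-one (racemic) | CC1=C(OCc2ccccc2)C(=O)C1O[Si](C)(C)C(C)(C)C | intermediate
12 | dimethyl pentadecanedioate | COC(=O)CCCCC-CCCCC-CCC-C(=O)OC | starting material
13 | dilithium 1,1,17,17-tetrabromoheptadeca-1,16-diene-2,16-diolate | [Li+].[Li+].[O-]C(=C(Br)Br)CCCCC-CCCCC-CCC-C([O-])=C(Br)Br | intermediate
14 | dilithium heptadeca-1,16-diyne-1,17-diolate | [Li+].[Li+].[O-]C#C-CCCCC-CCCCC-CCC-C#C[O-] | intermediate
15 | 1,17-bis[(TIPS)oxy]heptadeca-1,16-diyne | CC(C)[Si](C(C)C)(C(C)C)OC#C-CCCCC-CCCCC-CCC-C#CO[Si](C(C)C)(C(C)C)C(C)C | intermediate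
16 | (3E)-2-(benzyloxy)-4-[(TBS)oxy]-3-methylbuta-1,3-dien-1-one (vinylketene) | O=C=C(OCc1ccccc1)/C(C)=C/O[Si](C)(C)C(C)(C)C | intermediate
17 | 4-(benzyloxy)-4-{(1E)-1-[(TBS)oxy]prop-1-en-2-yl}-3-[(TIPS)oxy]-2-{15-[(TIPS)oxy]pentadec-14-yn-1-yl}cyclobut-2-en-1-one (racemic) | O=C1C(CCCCC-CCCCC-CCC-C#CO[Si](C(C)C)(C(C)C)C(C)C)=C(O[Si](C(C)C)(C(C)C)C(C)C)C1(OCc2ccccc2)/C(C)=C/O[Si](C)(C)C(C)(C)C | intermediate
18 | (3Z,5E)-4-(benzyloxy)-6-[(TBS)oxy]-5-methyl-3-[(TIPS)oxy]-2-{15-[(TIPS)oxy]pentadec-14-yn-1-yl}hexa-1,3,5-trien-1-one (dienylketene) | O=C=C(CCCCC-CCCCC-CCC-C#CO[Si](C(C)C)(C(C)C)C(C)C)/C(O[Si](C(C)C)(C(C)C)C(C)C)=C(OCc1ccccc1)\C(C)=C\O[Si](C)(C)C(C)(C)C | intermediate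
19 | 4-(benzyloxy)-6-[(TBS)oxy]-5-methyl-3-[(TIPS)oxy]-2-{15-[(TIPS)oxy]pentadec-14-yn-1-yl}cyclohexa-2,4-dien-1-one (racemic) | O=C1C(CCCCC-CCCCC-CCC-C#CO[Si](C(C)C)(C(C)C)C(C)C)=C(O[Si](C(C)C)(C(C)C)C(C)C)C(OCc2ccccc2)=C(C)C1O[Si](C)(C)C(C)(C)C | intermediate
20 | 4-(benzyloxy)-6-[(TBS)oxy]-5-methyl-3-[(TIPS)oxy]-2-{15-[(TIPS)oxy]pentadec-14-yn-1-yl}phenol | Oc1c(CCCCC-CCCCC-CCC-C#CO[Si](C(C)C)(C(C)C)C(C)C)c(O[Si](C(C)C)(C(C)C)C(C)C)c(OCc2ccccc2)c(C)c1O[Si](C)(C)C(C)(C)C | intermediate
21 | (3E)-4-[(TBS)oxy]-2-methoxy-3-methylbuta-1,3-dien-1-one (vinylketene) | O=C=C(OC)/C(C)=C/O[Si](C)(C)C(C)(C)C | intermediate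
22 | 4-methoxy-4-{(1E)-1-[(TBS)oxy]prop-1-en-2-yl}-3-[(TIPS)oxy]cyclobut-2-en-1-one carrying at C2 the 13-(ring-2 aryl)tridecyl chain of 25 (racemic) | O=C1C(CCCCC-CCCCC-CCC-c2c(O)c(O[Si](C)(C)C(C)(C)C)c(C)c(OCc3ccccc3)c2O[Si](C(C)C)(C(C)C)C(C)C)=C(O[Si](C(C)C)(C(C)C)C(C)C)C1(OC)/C(C)=C/O[Si](C)(C)C(C)(C)C | intermediate
23 | (3Z,5E)-6-[(TBS)oxy]-4-methoxy-5-methyl-3-[(TIPS)oxy]hexa-1,3,5-trien-1-one carrying at C2 the 13-(ring-2 aryl)tridecyl chain (dienylketene) | O=C=C(CCCCC-CCCCC-CCC-c1c(O)c(O[Si](C)(C)C(C)(C)C)c(C)c(OCc2ccccc2)c1O[Si](C(C)C)(C(C)C)C(C)C)/C(O[Si](C(C)C)(C(C)C)C(C)C)=C(OC)\C(C)=C\O[Si](C)(C)C(C)(C)C | intermediate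
24 | 6-[(TBS)oxy]-4-methoxy-5-methyl-3-[(TIPS)oxy]cyclohexa-2,4-dien-1-one carrying at C2 the 13-(ring-2 aryl)tridecyl chain (racemic) | O=C1C(CCCCC-CCCCC-CCC-c2c(O)c(O[Si](C)(C)C(C)(C)C)c(C)c(OCc3ccccc3)c2O[Si](C(C)C)(C(C)C)C(C)C)=C(O[Si](C(C)C)(C(C)C)C(C)C)C(OC)=C(C)C1O[Si](C)(C)C(C)(C)C | intermediate
25 | 2-{13-[5-(benzyloxy)-3-[(TBS)oxy]-2-hydroxy-4-methyl-6-[(TIPS)oxy]phenyl]tridecyl}-6-[(TBS)oxy]-4-methoxy-5-methyl-3-[(TIPS)oxy]phenol | COc1c(C)c(O[Si](C)(C)C(C)(C)C)c(O)c(CCCCC-CCCCC-CCC-c2c(O)c(O[Si](C)(C)C(C)(C)C)c(C)c(OCc3ccccc3)c2O[Si](C(C)C)(C(C)C)C(C)C)c1O[Si](C(C)C)(C(C)C)C(C)C | intermediate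
26 | 2-{13-[3-[(TBS)oxy]-2,5-dihydroxy-4-methyl-6-[(TIPS)oxy]phenyl]tridecyl}-6-[(TBS)oxy]-4-methoxy-5-methyl-3-[(TIPS)oxy]phenol | COc1c(C)c(O[Si](C)(C)C(C)(C)C)c(O)c(CCCCC-CCCCC-CCC-c2c(O)c(O[Si](C)(C)C(C)(C)C)c(C)c(O)c2O[Si](C(C)C)(C(C)C)C(C)C)c1O[Si](C(C)C)(C(C)C)C(C)C | intermediate
27 | 3-methyl-6-[13-(2,3,6-trihydroxy-5-methoxy-4-methylphenyl)tridecyl]benzene-1,2,4,5-tetrol | COc1c(C)c(O)c(O)c(CCCCC-CCCCC-CCC-c2c(O)c(O)c(C)c(O)c2O)c1O | intermediate
28 | 2,5-dihydroxy-3-[13-(2-hydroxy-5-methoxy-4-methyl-3,6-dioxocyclohexa-1,4-dien-1-yl)tridecyl]-6-methylcyclohexa-2,5-diene-1,4-dione | COC1=C(C)C(=O)C(O)=C(CCCCC-CCCCC-CCC-C2=C(O)C(=O)C(C)=C(O)C2=O)C1=O | target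

**Step count and risks**

Total step count: 12. Longest linear sequence: 8 steps (steps 4, 5, 6, 7, 9, 10, 11, 12, from squaric acid).

Steps most likely to fail:

1. Step 10 (key step). The transient vinylketene from 5 may be consumed by O-acylation of the free phenol of 20, or the long-chain ynol ether of 20, the limiting and valuable partner, may decay (1,3-silyl shift, protonolysis) before the [2+2] event. Fallback: each ring is closed on a simple ynol ether used in excess, and the two arenes are joined afterwards by metathesis; it sets out from 5 and 11 and comes back at 26. Purchased methyl undec-10-enoate F1 would be homologated as in step 8 to triisopropyl(dodec-11-en-1-yn-1-yloxy)silane F2, and F2 in twofold excess heated with 5 in toluene should give the ring-1 phenol with a dec-9-enyl chain F3. Purchased methyl hex-5-enoate F4 would give triisopropyl(hept-6-en-1-yn-1-yloxy)silane F5 in the same way, and F5 with 11 the ring-2 phenol with a pent-4-enyl chain F6. Cross-metathesis of F3 with a twofold excess of F6 (RuCl2(H2IMes)(=CH-C6H4-2-O-i-Pr), the second-generation Hoveyda–Grubbs catalyst, CH2Cl2, 40 °C) should give the internal alkene F7 as an E/Z mixture, which is of no consequence. Hydrogenation under the conditions of step 11 saturates the alkene and cleaves the benzyl ether in one operation to give 26.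

2. Step 9. A second annulation at the other terminus, and loss of the surviving ynol ether while the mono-adduct is separated on silica from the surplus of 15, may erode the supply of 20. Fallback: both annulations are run in one pot and the separation is deferred until the products differ in polarity; it sets out from 15 and comes back at 26. Compound 15 would be heated in toluene with equimolar amounts of 11 and 5, giving a statistical mixture of 25, the symmetrical bis(methoxy) bis-arene F8 and the symmetrical bis(benzyloxy) bis-arene F9. Hydrogenolysis of the unseparated mixture (H2, Pd/C, EtOAc) leaves F8 unchanged, converts 25 into 26 and F9 into the bis-debenzylated compound F10. These carry two, three and four free phenols and should be separable by chromatography under argon.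

3. Step 8. Homologation may stop after one ester terminus, and the polylithiated intermediates may precipitate, giving mixed ester/ynol ether products. Fallback: the ynolate is made by oxidation of an acetylide instead of by carbenoid rearrangement; it sets out from 12 and comes back at 15. Reduction of 12 with i-Bu2AlH (CH2Cl2, −78 °C) would give pentadecanedial F11. Ohira–Bestmann homologation (dimethyl (1-diazo-2-oxopropyl)phosphonate, K2CO3, MeOH) would give heptadeca-1,16-diyne F12. Double deprotonation with n-BuLi (THF, −78 °C) and oxidation of the bis-acetylide with LiOO-t-Bu (from t-BuOOH and LiN(SiMe3)2, −78 → 0 °C) should give the bis(ynolate) 14, which is trapped with i-Pr3SiOTf to give 15.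

**Further compounds**

F1 | step 10 | methyl undec-10-enoate (purchased) | C=C-CCCC-CCCC-C(=O)OC
F2 | step 10 | triisopropyl(dodec-11-en-1-yn-1-yloxy)silane | C=C-CCCC-CCCC-C#CO[Si](C(C)C)(C(C)C)C(C)C
F3 | step 10 | 6-[(TBS)oxy]-2-(dec-9-en-1-yl)-4-methoxy-5-methyl-3-[(TIPS)oxy]phenol | COc1c(C)c(O[Si](C)(C)C(C)(C)C)c(O)c(CCCC-CCCC-C=C)c1O[Si](C(C)C)(C(C)C)C(C)C
F4 | step 10 | methyl hex-5-enoate (purchased) | C=C-CCC-C(=O)OC
F5 | step 10 | triisopropyl(hept-6-en-1-yn-1-yloxy)silane | C=C-CCC-C#CO[Si](C(C)C)(C(C)C)C(C)C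
F6 | step 10 | 4-(benzyloxy)-6-[(TBS)oxy]-5-methyl-2-(pent-4-en-1-yl)-3-[(TIPS)oxy]phenol | Oc1c(CCC-C=C)c(O[Si](C(C)C)(C(C)C)C(C)C)c(OCc2ccccc2)c(C)c1O[Si](C)(C)C(C)(C)C
F7 | step 10 | 2-{13-[5-(benzyloxy)-3-[(TBS)oxy]-2-hydroxy-4-methyl-6-[(TIPS)oxy]phenyl]tridec-9-en-1-yl}-6-[(TBS)oxy]-4-methoxy-5-methyl-3-[(TIPS)oxy]phenol (E/Z mixture) | COc1c(C)c(O[Si](C)(C)C(C)(C)C)c(O)c(CCCC-CCCC-C=C-CCC-c2c(O)c(O[Si](C)(C)C(C)(C)C)c(C)c(OCc3ccccc3)c2O[Si](C(C)C)(C(C)C)C(C)C)c1O[Si](C(C)C)(C(C)C)C(C)C
F8 | step 9 | 2,2'-(tridecane-1,13-diyl)bis{6-[(TBS)oxy]-4-methoxy-5-methyl-3-[(TIPS)oxy]phenol} | COc1c(C)c(O[Si](C)(C)C(C)(C)C)c(O)c(CCCCC-CCCCC-CCC-c2c(O)c(O[Si](C)(C)C(C)(C)C)c(C)c(OC)c2O[Si](C(C)C)(C(C)C)C(C)C)c1O[Si](C(C)C)(C(C)C)C(C)C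
F9 | step 9 | 2,2'-(tridecane-1,13-diyl)bis{4-(benzyloxy)-6-[(TBS)oxy]-5-methyl-3-[(TIPS)oxy]phenol} | Oc1c(CCCCC-CCCCC-CCC-c2c(O)c(O[Si](C)(C)C(C)(C)C)c(C)c(OCc3ccccc3)c2O[Si](C(C)C)(C(C)C)C(C)C)c(O[Si](C(C)C)(C(C)C)C(C)C)c(OCc4ccccc4)c(C)c1O[Si](C)(C)C(C)(C)C
F10 | step 9 | 2,2'-(tridecane-1,13-diyl)bis{6-[(TBS)oxy]-5-methyl-3-[(TIPS)oxy]benzene-1,4-diol} | Oc1c(CCCCC-CCCCC-CCC-c2c(O)c(O[Si](C)(C)C(C)(C)C)c(C)c(O)c2O[Si](C(C)C)(C(C)C)C(C)C)c(O[Si](C(C)C)(C(C)C)C(C)C)c(O)c(C)c1O[Si](C)(C)C(C)(C)C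
F11 | step 8 | pentadecanedial | O=C-CCCCC-CCCCC-CCC-C=O
F12 | step 8 | heptadeca-1,16-diyne | C#C-CCCCC-CCCCC-CCC-C#C
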